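Which set-up turns the most E into L by the end?

| flask | E | J | G | remark | time |
|---|---|---|---|---|---|
| cedar | 0.10 M | 0.50 M | 30 µM | run made earlier |  |
| elm | 0.10 M | 0.34 M | 30 µM | run made earlier |  |
| maple | 0.10 M | 0.75 M | 30 µM | run made earlier |  |
| Tuesday's | 0.10 M | 0.500 M | 30 µM | a single well-mixed tank run continuously and read at steady state, 4.0 min in it on average |  |
| Monday's | 0.10 M (fed, over 3.20 min) | 0.500 M | 30 µM | a stirred flask in which E is dosed at a steady rate over 3.20 min without added volume, worked up at 4.0 min | 4.0 min |
| Friday's | 0.10 M | 0.500 M (fed, over 3.20 min) | 30 µM | a stirred flask in which J is dosed at a steady rate over 3.20 min without added volume, worked up at 4.0 min | 4.0 min |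
| Thursday's | 0.10 M | 0.500 M | 30 µM | everything together in a closed stirred flask, run for 4.0 min | 4.0 min |

- cedar (time / min: L / %, E / %): 0.167: 4.0, 95.6; 0.333: 8.0, 91.0; 0.667: 15.4, 83.9; 1.00: 23.4, 76.9; 1.33: 29.9, 69.6; 2.00: 42.4, 55.8; 2.50: 51.5, 47.1
- elm (time / min: L / %, E / %): 0.167: 2.6, 97.5; 0.500: 9.7, 90.1; 0.833: 15.2, 85.0; 1.33: 22.8, 76.4; 2.00: 34.1, 66.0; 2.50: 40.4, 59.0; 3.00: 46.4, 52.6
- maple (time / min: L / %, E / %): 0.250: 7.8, 90.9; 0.417: 12.9, 86.5; 0.667: 20.8, 79.1; 0.833: 24.9, 74.4; 1.33: 39.7, 59.7; 2.00: 53.0, 45.4; 3.00: 69.5, 24.4

(each reading ± 0.5 percentage points)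

- the stated concentrations are those of everything mixed, before any reaction; amounts are the same in each set-up
- on the list of suspects stand: E + G <-> X; J + X <-> Q; Q -> G + L; J + L -> D
- the feed brings no volume worth counting
- the earlier runs were made in a closed, stirred flask

- the set-up with the highest amount of L at the outlet or at the end, in percent of the E put in ("none" if the first two lie within 2 percentage points) (Tuesday's / Monday's / Friday's / Thursday's / none)
- amount of L at the outlet or at the end, in percent of the E put in, Tuesday's
- amount of L at the outlet or at the end, in percent of the E put in, Monday's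
- amount of L at the outlet or at the end, in percent of the E put in, Friday's
- amount of L at the outlet or at the end, in percent of the E put in, Thursday's

E is the limiting reagent, at 0.10 M against 0.500 M of J, so I write the balance of E. The cedar run has the same charges as Thursday's flask. At 2.50 min it holds 47.1% of E and 51.5% of L, so nearly all of the E lost stands as L. I take the loss of E in proportion to [E], with J and G as charged, and from that reading I get κ = 0.301 /min, the clearing constant, the share of the free E present that goes per minute: a pseudo-first-order constant.

Tuesday's tank looks nearly the same as Thursday's flask, with equal charges and 4.0 min on average. But the tank holds E at its outlet level throughout, while Thursday's flask starts from the whole charge. With [E]c the charge, my balances give: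

Thursday's: [E]/[E]c = exp(−κt) = 30.0%

Tuesday's: [E]/[E]c = 1/(1 + κt) = 45.4%

So I expect Tuesday's to keep 15 percentage points more E, and L to be near 70.0% on Thursday's and 54.6% on Tuesday's, less some D.

The forecast gives L of 59% on Tuesday's, 62% on Monday's, 53% on Friday's and 73% on Thursday's, and picks Thursday's. Of the tank it says “it runs at lower E throughout”. Its two figures stand above mine.

The flasks give 53.4% on Tuesday's, 53.6% on Monday's, 52.0% on Friday's and 68.9% on Thursday's, so Thursday's gives more L than any other.

    E + G ⇌ X (K = 9.80 /M, k = 5400 /M/s)
    J + X ⇌ Q (K = 2.10 /M, k = 630 /M/s)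
    Q → G + L (k = 47.0 /s)
    J + L → D (k = 0.00110 /M/s)

E ends at 40.4% on Tuesday's and 26.4% on Thursday's, each lower than κ gave. Friday's flask, with J dosed, shows what holds the turnover back: the main reason for its shortfall in L is the backward run from Q to J + X, for without that run L on Friday's goes from 52.0% to 94.7%. On the neighbour of Thursday's flask with 7.5 × 10⁻⁵ M of G, I scale κ with [G], by 2.50, and get E of 4.92%. The computed flask holds 1.3% of E, less than that, and 91.3% of L.

(The earlier runs and the new flask were generated by integration for substances that don't exist; noise was put on by code.)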